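The route rests on removing the two benzylic C7–O bonds of the erythro end units C and E, leaving a 7-deoxy pentamer. The feature used is that only the guaiacyl rings of C and E carry a free phenol para to C7, and each C7 is flanked by a C8 stereocentre bearing a C9 hydroxymethyl arm. In one operation Ag2O converts both phenols into quinone methides and phenylboronic acid, anchored on each C9–OH, returns oxygen to C7 from the C8-defined face, setting both erythro centres. The precursor is assembled from resolved syringaresinol by two inverting etherifications with antipodal 3-aryllactate triflates and an Evans syn-glycolate aldol for threo unit D.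

Key step: step 17

Remark on labels: rings A and B are the two syringyl rings of the furofuran core. Unit D (threo) sits on the oxygen of ring A, unit E (erythro) on the phenol oxygen of unit D, and unit C (erythro) on the oxygen of ring B. In each unit C7 is the benzylic carbon, C8 the aryloxy-bearing carbon and C9 the CH2OH carbon. Target descriptors: core 7R,8S,7'R,8'S; C 7S,8R; D 7R,8R; E 7R,8S. In the 7-deoxy series the same spatial arrangement at C8 reads 8S in C and 8R in E, because C9 then outranks C7.

Assumption: 4-formyl-2-methoxyphenyl acetate (the acetate of vanillin), 4-bromo-2-methoxyphenol and both enantiomers of methyl glycidate are bought. The 7R,8S,7'R,8'S enantiomer of syringaresinol is to be assigned after the resolution by comparing its chiroptical data with the recorded ones.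

Step 1
Reactants: 1 sinapyl alcohol (two molecules)
Product: 3 (±)-syringaresinol (racemic cis-fused furofuran, both aryl groups exo), via racemic bis(quinone methide) 2 (not isolated)
Conditions: FeCl3·6H2O (1.1 equiv per phenol), acetone/H2O, rt
Reagents that add atoms: sinapyl alcohol 1 (the second molecule of the dimerisation), COc1cc(/C=C/CO)cc(OC)c1O
Why: Oxidative phenol coupling: one-electron oxidation by trivalent iron gives the sinapyl radical, β–β coupling of two radicals gives the bis(quinone methide) 2, and each C9 hydroxyl closes onto the opposite C7 in a 5-exo oxa-conjugate addition, which fixes the cis ring fusion and the exo position of both aryl groups in racemic form.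

Step 2
Reactants: 3 (±)-syringaresinol
Product: 4 (7R,8S,7'R,8'S)-syringaresinol
Conditions: preparative HPLC on silica-bound cellulose tris(3,5-dimethylphenylcarbamate), hexane/EtOH
Reagents that add atoms: none
Why: Resolution of enantiomers by chromatography on a chiral polysaccharide phase separates the two mirror-image furofurans without any bond change, so the four core stereocentres are taken as the 7R,8S,7'R,8'S set from one of the two fractions.

Step 3
Reactants: 5 4-bromo-2-methoxyphenol
Product: 6 (4-bromo-2-methoxyphenoxy)triisopropylsilane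
Conditions: TIPSCl, imidazole, DMF, rt
Reagents that add atoms: triisopropylsilyl chloride, CC(C)[Si](Cl)(C(C)C)C(C)C
Why: Silyl ether formation from a phenol with a silyl chloride and imidazole; the bulky triisopropylsilyl group is chosen because it survives Grignard formation, carbonate bases and borohydride and is removed by fluoride.

Step 4
Reactants: 6 (4-bromo-2-methoxyphenoxy)triisopropylsilane
Product: 7 [3-methoxy-4-(triisopropylsilyloxy)phenyl]magnesium bromide (titrated THF stock solution)
Conditions: Mg turnings (I2 crystal), THF, 50 °C; titrated and kept under argon; one batch serves steps 5 and 12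
Reagents that add atoms: magnesium, [Mg]
Why: Grignard reagent formation by insertion of magnesium into the aryl C–Br bond, to which the aryl silyl ether and the methyl ether are inert; a THF solution of an arylmagnesium bromide keeps under argon, so a single batch can feed both epoxide openings.

Step 5
Reactants: 7 [3-methoxy-4-(triisopropylsilyloxy)phenyl]magnesium bromide; 8 methyl (R)-glycidate
Product: 9 methyl (2R)-2-hydroxy-3-[3-methoxy-4-(triisopropylsilyloxy)phenyl]propanoate
Conditions: CuI (10 mol %), THF, −40 → −20 °C; aq NH4Cl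
Reagents that add atoms: none
Why: Copper-catalysed SN2 opening of a glycidic ester by an aryl Grignard reagent at the unsubstituted epoxide carbon, which is faster than addition to the ester at low temperature and leaves the C2 stereocentre of 8 untouched, so 9 is the (R)-aryllactate.

Step 6
Reactants: 9 methyl (2R)-2-hydroxy-3-[3-methoxy-4-(triisopropylsilyloxy)phenyl]propanoate
Product: 10 methyl (2R)-3-[3-methoxy-4-(triisopropylsilyloxy)phenyl]-2-(trifluoromethylsulfonyloxy)propanoate
Conditions: Tf2O, 2,6-lutidine, CH2Cl2, −78 → −20 °C; used at once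
Reagents that add atoms: triflic anhydride, O=S(=O)(OS(=O)(=O)C(F)(F)F)C(F)(F)F
Why: Sulfonylation of a secondary α-hydroxy ester with triflic anhydride and a hindered pyridine base turns the hydroxyl into a leaving group with retention, since only the O–H bond is involved.

Step 7
Reactants: 4 (7R,8S,7'R,8'S)-syringaresinol; 10 (R)-triflate
Product: 11 ring B mono-ether of 4 carrying the (1S)-1-(methoxycarbonyl)-2-[3-methoxy-4-(triisopropylsilyloxy)phenyl]ethyl group (unit C as ester; ring A phenol free)
Conditions: 4 (3 equiv), K2CO3, MeCN, 0 °C → rt; excess 4 recovered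
Reagents that add atoms: none
Why: Williamson-type SN2 substitution of an α-triflyloxy ester by a phenoxide proceeds with inversion and sets C8 of unit C as S; the two phenols of C2-symmetric 4 are equivalent, so using 4 in excess holds the statistical reaction at the mono-ether and the surplus is recovered.

Step 8
Reactants: 12 (S)-4-benzyl-2-oxazolidinone; 13 bromoacetyl bromide
Product: 15 (S)-4-benzyl-3-(bromoacetyl)-2-oxazolidinone, via lithium oxazolidinide 14 (not isolated)
Conditions: n-BuLi, THF, −78 °C; then 13, −78 → 0 °C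
Reagents that add atoms: none
Why: N-Acylation of a lithiated oxazolidinone by an acid bromide at low temperature, the acyl bromide being far more electrophilic than the alkyl bromide of the same reagent.

Step 9
Reactants: 11 ring B mono-ether; 15 (S)-4-benzyl-3-(bromoacetyl)-2-oxazolidinone
Product: 16 glycolyl imide (ring A oxygen of 11 bearing CH2C(=O)N of the (S)-auxiliary)
Conditions: K2CO3, MeCN, rt
Reagents that add atoms: none
Why: Williamson ether synthesis in which the ring A phenoxide displaces bromide from the activated α-bromo imide under a weak carbonate base that leaves the imide and the α-aryloxy ester of unit C intact.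

Step 10
Reactants: 16 glycolyl imide; 17 4-formyl-2-methoxyphenyl acetate
Product: 20 syn-aldol adduct [(2S,3R)-3-(4-acetoxy-3-methoxyphenyl)-3-hydroxy-2-(ring A aryloxy)propanoyl imide; unit D with 7R and the future 8R centre], via Z-boron enolate 18 (not isolated), via boron aldolate 19 (not isolated)
Conditions: n-Bu2BOTf, i-Pr2NEt, CH2Cl2, −78 → 0 °C; 17, −78 → 0 °C; pH 7 buffer, MeOH, H2O2, 0 °C
Reagents that add atoms: none
Why: Boron-mediated Evans syn aldol reaction of a glycolate imide: soft enolisation gives the Z-boron enolate, which adds to the aldehyde through a closed chair transition state on the enolate face away from the benzyl group of the (S)-auxiliary, setting C8 and C7 of unit D together as the syn pair that becomes 7R,8R (threo), while the less acidic ester of unit C is not enolised.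

Step 11
Reactants: 20 syn-aldol adduct
Product: 21 phenolic pentol (unit D as free (7R,8R)-triol with free phenol; unit C as (8S) 7-deoxy alcohol with silylated phenol)
Conditions: LiBH4, THF/MeOH, 0 °C → rt
Reagents that add atoms: none
Why: Borohydride reduction by LiBH4 cleaves the imide reductively to the C9 alcohol of unit D with release of the auxiliary, reduces the methyl ester of unit C to its C9 alcohol and cleaves the aryl acetate to the free phenol of unit D in one operation without touching a stereocentre.

Step 12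
Reactants: 7 [3-methoxy-4-(triisopropylsilyloxy)phenyl]magnesium bromide; 22 methyl (S)-glycidate
Product: 23 methyl (2S)-2-hydroxy-3-[3-methoxy-4-(triisopropylsilyloxy)phenyl]propanoate
Conditions: CuI (10 mol %), THF, −40 → −20 °C; aq NH4Cl
Reagents that add atoms: none
Why: Copper-catalysed SN2 opening of the glycidic ester by the aryl Grignard reagent at the unsubstituted epoxide carbon, which carries the C2 configuration of 22 unchanged into the (S)-aryllactate.

Step 13
Reactants: 23 methyl (2S)-2-hydroxy-3-[3-methoxy-4-(triisopropylsilyloxy)phenyl]propanoate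
Product: 24 methyl (2S)-3-[3-methoxy-4-(triisopropylsilyloxy)phenyl]-2-(trifluoromethylsulfonyloxy)propanoate
Conditions: Tf2O, 2,6-lutidine, CH2Cl2, −78 → −20 °C; used at once
Reagents that add atoms: triflic anhydride, O=S(=O)(OS(=O)(=O)C(F)(F)F)C(F)(F)F
Why: Sulfonylation of the secondary α-hydroxy ester with triflic anhydride and a hindered pyridine base activates C8 with retention of configuration.

Step 14
Reactants: 21 phenolic pentol; 24 (S)-triflate
Product: 25 unit E ester (phenol oxygen of unit D bearing the (1R)-1-(methoxycarbonyl)-2-[3-methoxy-4-(triisopropylsilyloxy)phenyl]ethyl group)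
Conditions: K2CO3, MeCN, 0 °C → rt
Reagents that add atoms: none
Why: SN2 substitution of the α-triflyloxy ester by a phenoxide with inversion sets C8 of unit E (R in the ester and in the 7-deoxy alcohol); carbonate ionises only the single free phenol of 21, so the three aliphatic hydroxyls are not alkylated.

Step 15
Reactants: 25 unit E ester
Product: 26 bis(triisopropylsilyl) ether of the 7-deoxy precursor
Conditions: LiBH4, THF/MeOH, 0 °C → rt
Reagents that add atoms: none
Why: Reduction of an α-aryloxy ester to the primary alcohol by LiBH4, to which the silyl ethers, the benzylic alcohol and the furofuran are inert.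

Step 16
Reactants: 26 bis(triisopropylsilyl) ether
Product: 27 7-deoxy precursor (target without the C7 hydroxyls of units C and E)
Conditions: n-Bu4NF, AcOH, THF, 0 °C → rt
Reagents that add atoms: none
Why: Fluoride cleavage of the two aryl silyl ethers driven by the strong Si–F bond, buffered with acetic acid so that the phenols are released under near-neutral conditions.

Step 17
Reactants: 27 7-deoxy precursor; 28 phenylboronic acid
Product: 32 CNP0316493.1, via boron-loaded precursor 29 (not isolated), via bis(quinone methide) 30 (not isolated), via tris(boronate) 31 (not isolated)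
Conditions: 28 (4 equiv), 4 Å molecular sieves, CH2Cl2, rt; Ag2O (2.5 equiv), i-Pr2NEt (0.2 equiv), dark, 0 °C → rt; filter; HN(CH2CH2OH)2, THF, rt
Reagents that add atoms: none
Why: Proposed new method: Ag2O removes two electrons and two protons from each free 4-alkyl-2-methoxyphenol (the guaiacyl rings of units C and E), giving quinone methides whose exocyclic carbon is C7, and the boron-bound hydroxyl of the phenylboronic hemiester that already sits on the neighbouring C9 oxygen, made more nucleophilic by the catalytic amine, then adds to C7 and restores the phenol, so that the C7 oxygen atoms come from 28. The closest known reactions are the Ag2O dehydrogenation of 4-alkylphenols to quinone methides and the amine-promoted intramolecular oxa-Michael addition of boronic acid hemiesters of hydroxy enones, which have not been combined on a quinone methide. Each of the two new 1,3,2-dioxaborinane rings (O–C7–C8–C9–O–B) closes in the 6-exo-trig mode, whereas the third boronate ring, on the 1,3-diol of unit D, arises by plain condensation and serves only as a mask. Each new C7 centre is controlled by its own C8 centre: 1,3-allylic strain places the C8 hydrogen in the plane of the quinone methide, so the C9–O–B tether and the C8 aryloxy group lie on opposite faces, and delivery from the tether face through a chair with the aryl and aryloxy groups both equatorial gives the trans-4,5-disubstituted boronate, that is the erythro unit (7S,8R in C and 7R,8S in E). The step needs chemoselectivity for the two end rings and regioselectivity for C7, and the substrate secures both, because rings A and B and the ring of unit D have no free phenol and cannot become quinone methides, while pre-formed boronates and molecular sieves keep the tethered oxygen as the only nucleophile within reach of each C7. Diethanolamine finally takes boron off all three boronates under neutral conditions that do not ionise the new 4-hydroxybenzyl alcohols.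

Compound list
1 | sinapyl alcohol | COc1cc(/C=C/CO)cc(OC)c1O | starting material
2 | racemic β–β-coupled bis(quinone methide) of 1 (C2-symmetric diastereomer, written as the pair of enantiomers; alkene geometry not defined) | COC1=CC(=C[C@H](CO)[C@@H](CO)C=C2C=C(OC)C(=O)C(OC)=C2)C=C(OC)C1=O.COC1=CC(=C[C@@H](CO)[C@H](CO)C=C2C=C(OC)C(=O)C(OC)=C2)C=C(OC)C1=O | intermediate (not isolated)
3 | (±)-syringaresinol, written as the pair of enantiomers | Oc1c(OC)cc([C@@H]2OC[C@@H]3[C@H]2CO[C@H]3c2cc(OC)c(O)c(OC)c2)cc1OC.Oc1c(OC)cc([C@H]2OC[C@H]3[C@@H]2CO[C@@H]3c2cc(OC)c(O)c(OC)c2)cc1OC | intermediate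
4 | (7R,8S,7'R,8'S)-syringaresinol | Oc1c(OC)cc([C@@H]2OC[C@@H]3[C@H]2CO[C@H]3c2cc(OC)c(O)c(OC)c2)cc1OC | intermediate
5 | 4-bromo-2-methoxyphenol | COc1cc(Br)ccc1O | starting material
6 | (4-bromo-2-methoxyphenoxy)triisopropylsilane | COc1cc(Br)ccc1O[Si](C(C)C)(C(C)C)C(C)C | intermediate
7 | [3-methoxy-4-(triisopropylsilyloxy)phenyl]magnesium bromide (THF stock solution) | COc1cc([Mg]Br)ccc1O[Si](C(C)C)(C(C)C)C(C)C | intermediate
8 | methyl (R)-glycidate (methyl (2R)-oxirane-2-carboxylate) | COC(=O)[C@H]1CO1 | starting material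
9 | methyl (2R)-2-hydroxy-3-[3-methoxy-4-(triisopropylsilyloxy)phenyl]propanoate | COC(=O)[C@H](O)Cc1ccc(O[Si](C(C)C)(C(C)C)C(C)C)c(OC)c1 | intermediate
10 | methyl (2R)-3-[3-methoxy-4-(triisopropylsilyloxy)phenyl]-2-(trifluoromethylsulfonyloxy)propanoate | COC(=O)[C@H](OS(=O)(=O)C(F)(F)F)Cc1ccc(O[Si](C(C)C)(C(C)C)C(C)C)c(OC)c1 | intermediate
11 | ring B mono-ether of 4 with unit C as its (8S) methyl ester; ring A phenol free | Oc1c(OC)cc([C@@H]2OC[C@@H]3[C@H]2CO[C@H]3c2cc(OC)c(O[C@H](C(=O)OC)Cc3ccc(O[Si](C(C)C)(C(C)C)C(C)C)c(OC)c3)c(OC)c2)cc1OC | intermediate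
12 | (S)-4-benzyl-2-oxazolidinone | O=C1N[C@@H](Cc2ccccc2)CO1 | starting material
13 | bromoacetyl bromide | O=C(Br)CBr | starting material
14 | lithium salt of 12 (N-lithio oxazolidinone) | [Li]N1[C@@H](Cc2ccccc2)COC1=O | intermediate (not isolated)
15 | (S)-4-benzyl-3-(bromoacetyl)-2-oxazolidinone | O=C(CBr)N1[C@@H](Cc2ccccc2)COC1=O | intermediate
16 | glycolyl imide: ring A oxygen of 11 bearing CH2C(=O)N of the (S)-auxiliary | O=C(COc1c(OC)cc([C@@H]2OC[C@@H]3[C@H]2CO[C@H]3c2cc(OC)c(O[C@H](C(=O)OC)Cc3ccc(O[Si](C(C)C)(C(C)C)C(C)C)c(OC)c3)c(OC)c2)cc1OC)N1[C@@H](Cc2ccccc2)COC1=O | intermediate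
17 | 4-formyl-2-methoxyphenyl acetate (vanillin acetate) | CC(=O)Oc1ccc(C=O)cc1OC | starting material
18 | Z-(dibutylboryl) enolate of 16 | CCCCB(CCCC)O/C(=C\Oc1c(OC)cc([C@@H]2OC[C@@H]3[C@H]2CO[C@H]3c2cc(OC)c(O[C@H](C(=O)OC)Cc3ccc(O[Si](C(C)C)(C(C)C)C(C)C)c(OC)c3)c(OC)c2)cc1OC)N1[C@@H](Cc2ccccc2)COC1=O | intermediate (not isolated)
19 | dibutylboryl aldolate of 20 | CC(=O)Oc1ccc([C@@H](OB(CCCC)CCCC)[C@@H](C(=O)N2[C@@H](Cc3ccccc3)COC2=O)Oc2c(OC)cc([C@@H]3OC[C@@H]4[C@H]3CO[C@H]4c3cc(OC)c(O[C@H](C(=O)OC)Cc4ccc(O[Si](C(C)C)(C(C)C)C(C)C)c(OC)c4)c(OC)c3)cc2OC)cc1OC | intermediate (not isolated)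
20 | syn-aldol adduct: (2S,3R)-3-(4-acetoxy-3-methoxyphenyl)-3-hydroxy-2-(ring A aryloxy)propanoyl imide, unit C still as methyl ester | CC(=O)Oc1ccc([C@@H](O)[C@@H](C(=O)N2[C@@H](Cc3ccccc3)COC2=O)Oc2c(OC)cc([C@@H]3OC[C@@H]4[C@H]3CO[C@H]4c3cc(OC)c(O[C@H](C(=O)OC)Cc4ccc(O[Si](C(C)C)(C(C)C)C(C)C)c(OC)c4)c(OC)c3)cc2OC)cc1OC | intermediate
21 | phenolic pentol: unit D (7R,8R)-triol with free phenol on ring A; unit C (8S) 7-deoxy alcohol with silylated phenol on ring B | Oc1ccc([C@@H](O)[C@@H](CO)Oc2c(OC)cc([C@@H]3OC[C@@H]4[C@H]3CO[C@H]4c3cc(OC)c(O[C@H](CO)Cc4ccc(O[Si](C(C)C)(C(C)C)C(C)C)c(OC)c4)c(OC)c3)cc2OC)cc1OC | intermediate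
22 | methyl (S)-glycidate (methyl (2S)-oxirane-2-carboxylate) | COC(=O)[C@@H]1CO1 | starting material
23 | methyl (2S)-2-hydroxy-3-[3-methoxy-4-(triisopropylsilyloxy)phenyl]propanoate | COC(=O)[C@@H](O)Cc1ccc(O[Si](C(C)C)(C(C)C)C(C)C)c(OC)c1 | intermediate
24 | methyl (2S)-3-[3-methoxy-4-(triisopropylsilyloxy)phenyl]-2-(trifluoromethylsulfonyloxy)propanoate | COC(=O)[C@@H](OS(=O)(=O)C(F)(F)F)Cc1ccc(O[Si](C(C)C)(C(C)C)C(C)C)c(OC)c1 | intermediate
25 | unit E ester: 21 etherified at the unit D phenol with the (8R) methyl 3-aryl-propanoate unit | COc1cc(C[C@H](C(=O)OC)Oc2ccc([C@@H](O)[C@@H](CO)Oc3c(OC)cc([C@@H]4OC[C@@H]5[C@H]4CO[C@H]5c4cc(OC)c(O[C@H](CO)Cc5ccc(O[Si](C(C)C)(C(C)C)C(C)C)c(OC)c5)c(OC)c4)cc3OC)cc2OC)ccc1O[Si](C(C)C)(C(C)C)C(C)C | intermediate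
26 | bis(triisopropylsilyl) ether of the 7-deoxy precursor | COc1cc(C[C@H](CO)Oc2ccc([C@@H](O)[C@@H](CO)Oc3c(OC)cc([C@@H]4OC[C@@H]5[C@H]4CO[C@H]5c4cc(OC)c(O[C@H](CO)Cc5ccc(O[Si](C(C)C)(C(C)C)C(C)C)c(OC)c5)c(OC)c4)cc3OC)cc2OC)ccc1O[Si](C(C)C)(C(C)C)C(C)C | intermediate
27 | 7-deoxy precursor: target lacking the C7 hydroxyls of units C (8S) and E (8R); unit D 7R,8R | COc1cc(C[C@H](CO)Oc2ccc([C@@H](O)[C@@H](CO)Oc3c(OC)cc([C@@H]4OC[C@@H]5[C@H]4CO[C@H]5c4cc(OC)c(O[C@H](CO)Cc5ccc(O)c(OC)c5)c(OC)c4)cc3OC)cc2OC)ccc1O | intermediate
28 | phenylboronic acid | OB(O)c1ccccc1 | starting material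
29 | boron-loaded precursor: C9 phenylboronic hemiesters on units C and E, cyclic phenylboronate on the 1,3-diol of unit D | COc1cc(C[C@H](COB(O)c2ccccc2)Oc2ccc([C@H]6OB(c7ccccc7)OC[C@H]6Oc3c(OC)cc([C@@H]4OC[C@@H]5[C@H]4CO[C@H]5c4cc(OC)c(O[C@H](COB(O)c5ccccc5)Cc5ccc(O)c(OC)c5)c(OC)c4)cc3OC)cc2OC)ccc1O | intermediate (not isolated)
30 | bis(quinone methide) of 29 (both end rings as 2-methoxy-4-alkylidenecyclohexa-2,5-dienones; alkene geometry not defined) | COC1=CC(=C[C@H](COB(O)c2ccccc2)Oc2ccc([C@H]6OB(c7ccccc7)OC[C@H]6Oc3c(OC)cc([C@@H]4OC[C@@H]5[C@H]4CO[C@H]5c4cc(OC)c(O[C@H](COB(O)c5ccccc5)C=C5C=CC(=O)C(OC)=C5)c(OC)c4)cc3OC)cc2OC)C=CC1=O | intermediate (not isolated)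
31 | tris(phenylboronate) of the target (trans-4-aryl-5-aryloxy-2-phenyl-1,3,2-dioxaborinanes in units C and E, cyclic boronate in unit D) | COc1cc([C@H]8OB(c9ccccc9)OC[C@@H]8Oc2ccc([C@H]6OB(c7ccccc7)OC[C@H]6Oc3c(OC)cc([C@@H]4OC[C@@H]5[C@H]4CO[C@H]5c4cc(OC)c(O[C@@H]6COB(c7ccccc7)O[C@H]6c5ccc(O)c(OC)c5)c(OC)c4)cc3OC)cc2OC)ccc1O | intermediate (not isolated)
32 | CNP0316493.1 | COc1cc([C@@H](O)[C@H](CO)Oc2ccc([C@@H](O)[C@@H](CO)Oc3c(OC)cc([C@@H]4OC[C@@H]5[C@H]4CO[C@H]5c4cc(OC)c(O[C@H](CO)[C@@H](O)c5ccc(O)c(OC)c5)c(OC)c4)cc3OC)cc2OC)ccc1O | target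

Total step count: 17 (the resolution counted as a step).
Longest linear sequence: 12 steps (steps 3, 4, 5, 6, 7, 9, 10, 11, 14, 15, 16, 17).

Steps most likely to fail

1. Step 17. The phenoxyl radicals formed on the way to the quinone methides may couple at the unsubstituted C5 positions. The quinone methides may tautomerise to C7=C8 enol ethers before ring closure. Adventitious water may add to C7 from either face, giving both C7 epimers. Fallback by known reactions, setting out from 27 and returning at 32: the 1,3-diol of unit D is tied up with 2,2-dimethoxypropane and PPTS as the unit D acetonide F1. The two 4-alkylphenol termini are oxidised with DDQ in aqueous dioxane at 0 °C to the bis(7-ketone) F2. This is the documented path from 4-alkylphenols to 4-hydroxyaryl ketones through quinone methide, hydration and a second dehydrogenation; it relies on free phenols reacting faster than the etherified benzylic positions. The ketones are reduced with Zn(BH4)2 in Et2O/THF, where hydride delivery inside the chelate between the carbonyl and the C8 aryloxy oxygen gives the erythro alcohols, as the acetonide of the target F3. Aqueous acetic acid in THF at rt then removes the acetonide to give 32.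

2. Step 10. The boron triflate may be sequestered by the many ether oxygens, leaving enolisation incomplete. Enolisation may occur at the α-aryloxy ester of unit C. Facial selectivity may erode on this large substrate. Fallback, setting out from 11 and returning at 21: the second enolisable carbonyl is removed before the C–C bond is made. The ester of 11 is reduced with LiBH4 to the primary alcohol F4. Its ring A phenol is alkylated with 15 (K2CO3, MeCN) to the glycolyl imide F5. The same boron aldol with 17 is run with one extra equivalent each of n-Bu2BOTf and i-Pr2NEt to cover the free hydroxyl, giving the aldol adduct F6. LiBH4 reduction of F6 rejoins the route at 21.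

3. Step 7. Base-induced loss of triflic acid from 10 to the cinnamate may outrun substitution by the hindered 2,6-dimethoxyphenoxide, and over-alkylation to the bis-ether may consume resolved diphenol. Fallback, setting out from 4 and 9 and returning at 11: a Mitsunobu etherification (PPh3, DIAD, THF, 0 °C → rt) couples the hydroxy ester 9 directly with excess 4, with inversion at C8 and without base or triflate. It makes no new compound (F0).

Further compounds
F1 | step 17 | unit D acetonide of 27 | COc1cc(C[C@H](CO)Oc2ccc([C@H]6OC(C)(C)OC[C@H]6Oc3c(OC)cc([C@@H]4OC[C@@H]5[C@H]4CO[C@H]5c4cc(OC)c(O[C@H](CO)Cc5ccc(O)c(OC)c5)c(OC)c4)cc3OC)cc2OC)ccc1O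
F2 | step 17 | bis(7-ketone) of F1 (C7 carbonyl in units C and E) | COc1cc(C(=O)[C@H](CO)Oc2ccc([C@H]6OC(C)(C)OC[C@H]6Oc3c(OC)cc([C@@H]4OC[C@@H]5[C@H]4CO[C@H]5c4cc(OC)c(O[C@H](CO)C(=O)c5ccc(O)c(OC)c5)c(OC)c4)cc3OC)cc2OC)ccc1O
F3 | step 17 | unit D acetonide of the target | COc1cc([C@@H](O)[C@H](CO)Oc2ccc([C@H]6OC(C)(C)OC[C@H]6Oc3c(OC)cc([C@@H]4OC[C@@H]5[C@H]4CO[C@H]5c4cc(OC)c(O[C@H](CO)[C@@H](O)c5ccc(O)c(OC)c5)c(OC)c4)cc3OC)cc2OC)ccc1O
F4 | step 10 | ester-reduced mono-ether (11 with CH2OH in place of CO2Me) | Oc1c(OC)cc([C@@H]2OC[C@@H]3[C@H]2CO[C@H]3c2cc(OC)c(O[C@H](CO)Cc3ccc(O[Si](C(C)C)(C(C)C)C(C)C)c(OC)c3)c(OC)c2)cc1OC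
F5 | step 10 | glycolyl imide of F4 | O=C(COc1c(OC)cc([C@@H]2OC[C@@H]3[C@H]2CO[C@H]3c2cc(OC)c(O[C@H](CO)Cc3ccc(O[Si](C(C)C)(C(C)C)C(C)C)c(OC)c3)c(OC)c2)cc1OC)N1[C@@H](Cc2ccccc2)COC1=O
F6 | step 10 | syn-aldol adduct from F5 (20 with CH2OH in place of CO2Me in unit C) | CC(=O)Oc1ccc([C@@H](O)[C@@H](C(=O)N2[C@@H](Cc3ccccc3)COC2=O)Oc2c(OC)cc([C@@H]3OC[C@@H]4[C@H]3CO[C@H]4c3cc(OC)c(O[C@H](CO)Cc4ccc(O[Si](C(C)C)(C(C)C)C(C)C)c(OC)c4)c(OC)c3)cc2OC)cc1OC
F0 | step 7 | none | none
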